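**Retrosynthetic overview**
1. Target 20 ← 18 by removing the 7‑O‑(2‑trimethylsilylethyl) group with fluoride and the 3‑O‑MOM group with dilute acid.
2. Feature used: ring A (C4a, C5–C8, C8a) carries oxygen at C5, C7 and C8 and hydrogen at C6, and shares the C4a=C8a edge with the γ‑pyrone ring C. It is cut at C4a–C5 back to a 3‑alkoxy‑4‑methoxycyclobutenone attached to C8a (pyranone C6) of a finished B–C unit (15 → 18, thermal 4π opening then 6π closure).
3. 15 ← C8–C8a bond: C6‑magnesiated pyranone 7 adds to semisquarate 12 (from squaric acid 8), then O‑methylation.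
4. 7 ← pyromeconic acid 4 by C2 iodination, MOM protection and Suzuki coupling with boronate 3 (from 1 and prenyl bromide 2).
5. Ring order: rings B and C are bought and joined in step 4; ring A is formed last, in step 10.

Key step: step 10

Remark on the chemistry: the target has no stereocentre and no stereogenic double bond, so "single enantiomer" sets no stereochemical task. The stereocentres of 11, 14, 15 and 17 are racemic and are all erased on the way to 18.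

**Step 1**
Reactants: 1 4‑hydroxyphenylboronic acid pinacol ester; 2 prenyl bromide
Product: 3 4,4,5,5‑tetramethyl‑2‑[4‑(3‑methylbut‑2‑enyloxy)phenyl]‑1,3,2‑dioxaborolane
Conditions: K2CO3, acetone, 50 °C
Reagents that add atoms: none
Why: Williamson O‑alkylation of the phenoxide at the primary allylic bromide (SN2); carbonate in acetone leaves the pinacol boronate intact.

**Step 2**
Reactants: 4 pyromeconic acid (3‑hydroxy‑4H‑pyran‑4‑one)
Product: 5 3‑hydroxy‑2‑iodo‑4H‑pyran‑4‑one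
Conditions: NaOH (1.0 equiv), I2 (1.0 equiv), H2O, 0 °C → rt
Reagents that add atoms: iodine, II
Why: Electrophilic iodination of the enolate at C2, the enol carbon ortho to the hydroxyl (the phenol‑type ortho‑halogenation known for 3‑hydroxy‑4‑pyranones such as kojic acid), which should outrun attack at C5.

**Step 3**
Reactants: 5 3‑hydroxy‑2‑iodo‑4H‑pyran‑4‑one
Product: 6 2‑iodo‑3‑(methoxymethoxy)‑4H‑pyran‑4‑one
Conditions: MOMCl, iPr2NEt, CH2Cl2, 0 °C → rt
Reagents that add atoms: chloromethyl methyl ether, COCCl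
Why: O‑alkylation of the acidic enolic hydroxyl (acetal protection), giving a group that tolerates Pd catalysis, amide bases, heat and fluoride.

**Step 4**
Reactants: 6 2‑iodo‑3‑(methoxymethoxy)‑4H‑pyran‑4‑one; 3 4,4,5,5‑tetramethyl‑2‑[4‑(3‑methylbut‑2‑enyloxy)phenyl]‑1,3,2‑dioxaborolane
Product: 7 3‑(methoxymethoxy)‑2‑[4‑(3‑methylbut‑2‑enyloxy)phenyl]‑4H‑pyran‑4‑one
Conditions: Pd(dppf)Cl2 (5 mol %), K3PO4, 1,4‑dioxane/H2O (10:1), 80 °C
Reagents that add atoms: none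
Why: Suzuki–Miyaura coupling; oxidative addition into the activated β‑iodo‑enone C2–I bond is fast, and the MOM acetal and the prenyl ether are inert to Pd(0)/phosphate.

**Step 5**
Reactants: 8 squaric acid
Product: 9 3,4‑dichlorocyclobut‑3‑ene‑1,2‑dione (squaryl dichloride)
Conditions: (COCl)2 (2.2 equiv), DMF (cat.), CH2Cl2, 40 °C
Reagents that add atoms: oxalyl chloride, O=C(Cl)C(Cl)=O
Why: Vilsmeier‑type chlorodehydroxylation of the two vinylogous acid hydroxyls, the standard preparation of squaryl dichloride.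

**Step 6**
Reactants: 9 3,4‑dichlorocyclobut‑3‑ene‑1,2‑dione
Product: 10 3,4‑bis[2‑(trimethylsilyl)ethoxy]cyclobut‑3‑ene‑1,2‑dione
Conditions: Me3SiCH2CH2OH (2.1 equiv), 2,6‑lutidine (2.2 equiv), CH2Cl2, −20 °C → rt
Reagents that add atoms: 2‑(trimethylsilyl)ethanol, C[Si](C)(C)CCO
Why: Addition–elimination of the alcohol at the vinylogous acid chloride carbons (esterification); the hindered pyridine only scavenges HCl, which protects the β‑silyl alcohol from acid.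

**Step 7**
Reactants: 10 3,4‑bis[2‑(trimethylsilyl)ethoxy]cyclobut‑3‑ene‑1,2‑dione
Product: 12 3‑[2‑(trimethylsilyl)ethoxy]cyclobut‑3‑ene‑1,2‑dione, via hydroxycyclobutenone 11 (not isolated)
Conditions: LiAlH(OtBu)3 (1.05 equiv), THF, −78 → −20 °C; then 2 M HCl, CH2Cl2, rt
Reagents that add atoms: water, O
Why: The bulky hydride adds once, 1,2, to a squarate carbonyl; acid then ionises the carbinol of 11 to an alkoxy‑stabilised cyclobutenyl cation that water captures at the far alkoxy carbon with loss of one silylethanol (the known semisquarate synthesis from dialkyl squarates).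

**Step 8**
Reactants: 7 3‑(methoxymethoxy)‑2‑[4‑(3‑methylbut‑2‑enyloxy)phenyl]‑4H‑pyran‑4‑one; 12 3‑[2‑(trimethylsilyl)ethoxy]cyclobut‑3‑ene‑1,2‑dione
Product: 14 4‑hydroxy‑4‑{5‑(methoxymethoxy)‑6‑[4‑(3‑methylbut‑2‑enyloxy)phenyl]‑4‑oxo‑4H‑pyran‑2‑yl}‑3‑[2‑(trimethylsilyl)ethoxy]cyclobut‑2‑en‑1‑one (racemic), via pyranonylmagnesium chloride 13 (not isolated)
Conditions: TMPMgCl·LiCl (1.15 equiv), THF, −40 °C, 1 h; then 12 (1.3 equiv), −78 → −40 °C; aq NH4Cl
Reagents that add atoms: none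
Why: Deprotonative magnesiation by the hindered TMP amide at C6–H (the vinylic proton next to ring oxygen, the counterpart of C2–H of chromones and the only such site once C2 is arylated) gives a Grignard reagent that adds 1,2 to the ketone carbonyl of 12 next to the alkoxy carbon, the other carbonyl being deactivated as a vinylogous ester; this regiochemistry fixes the later ring‑A pattern, and the new quaternary carbinol is racemic and is erased in step 10.

**Step 9**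
Reactants: 14 4‑hydroxy‑4‑{5‑(methoxymethoxy)‑6‑[4‑(3‑methylbut‑2‑enyloxy)phenyl]‑4‑oxo‑4H‑pyran‑2‑yl}‑3‑[2‑(trimethylsilyl)ethoxy]cyclobut‑2‑en‑1‑one
Product: 15 4‑methoxy‑4‑{5‑(methoxymethoxy)‑6‑[4‑(3‑methylbut‑2‑enyloxy)phenyl]‑4‑oxo‑4H‑pyran‑2‑yl}‑3‑[2‑(trimethylsilyl)ethoxy]cyclobut‑2‑en‑1‑one (racemic)
Conditions: MeI (10 equiv), Ag2O (2 equiv), 4 Å MS, MeCN, rt, dark
Reagents that add atoms: iodomethane, CI
Why: Purdie methylation of the acidic α‑ketol‑type tertiary alcohol under neutral conditions that form no free alkoxide (which could trigger anionic ring opening) and are too mild to O‑methylate the pyranone carbonyl.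

**Step 10**
Reactants: 15 4‑methoxy‑4‑{5‑(methoxymethoxy)‑6‑[4‑(3‑methylbut‑2‑enyloxy)phenyl]‑4‑oxo‑4H‑pyran‑2‑yl}‑3‑[2‑(trimethylsilyl)ethoxy]cyclobut‑2‑en‑1‑one
Product: 18 5‑hydroxy‑8‑methoxy‑3‑(methoxymethoxy)‑2‑[4‑(3‑methylbut‑2‑enyloxy)phenyl]‑7‑[2‑(trimethylsilyl)ethoxy]‑4H‑chromen‑4‑one, via vinylketene 16 (not isolated), via dienone 17 (not isolated)
Conditions: PhMe (0.01 M, degassed), 110 °C, Ar
Reagents that add atoms: none
Why: Heating opens the cyclobutenone by conrotatory 4π electrocyclic cleavage of the C1–C4 bond, the methoxy donor turning outward so that the pyranonyl group lies cis to the ketene in vinylketene 16. The dienylketene (pyranone C5=C6, the enol‑ether C=C and the ketene C=C) then closes by a thermally allowed disrotatory 6π electrocyclisation, which forms the C4a–C5 bond and the six‑membered carbocycle, ring A, as dienone 17. The C4a–H of 17, flanked by two carbonyls, should enolise at once to the aromatic, hydrogen‑bonded 5‑phenol 18, so the transient C4a centre and the racemic C4 centre of 15 both vanish and no stereocentre is created. The closest known reaction type is the Moore rearrangement of 4‑aryl‑, 4‑heteroaryl‑ and 4‑alkenyl‑4‑alkoxycyclobutenones to hydroquinone monoethers. The step needs closure at pyranone C5 only and an intact prenyl ether: C6 has ring oxygen as its other neighbour, so C5 is the sole terminus; the ring‑A pattern (C=O → C5–OH, CH → C6–H, C–OCH2CH2SiMe3 → C7, C–OMe → C8) was fixed in step 8; and neutral heating at 110 °C lies well below the aromatic Claisen threshold of an aryl prenyl ether.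

**Step 11**
Reactants: 18 5‑hydroxy‑8‑methoxy‑3‑(methoxymethoxy)‑2‑[4‑(3‑methylbut‑2‑enyloxy)phenyl]‑7‑[2‑(trimethylsilyl)ethoxy]‑4H‑chromen‑4‑one
Product: 19 5,7‑dihydroxy‑8‑methoxy‑3‑(methoxymethoxy)‑2‑[4‑(3‑methylbut‑2‑enyloxy)phenyl]‑4H‑chromen‑4‑one
Conditions: TBAF (3 equiv), THF/DMF, 60 °C; then aq NH4Cl
Reagents that add atoms: none
Why: Fluoride attack at silicon triggers β‑fragmentation (Peterson‑type) to ethene, Me3SiF and the vinylogously acidic 7‑phenoxide; the MOM acetal and the prenyl ether are inert to fluoride, and the 3‑oxygen stays protected under these basic conditions.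

**Step 12**
Reactants: 19 5,7‑dihydroxy‑8‑methoxy‑3‑(methoxymethoxy)‑2‑[4‑(3‑methylbut‑2‑enyloxy)phenyl]‑4H‑chromen‑4‑one
Product: 20 3,5,7‑trihydroxy‑8‑methoxy‑2‑[4‑(3‑methylbut‑2‑enyloxy)phenyl]‑4H‑chromen‑4‑one (target)
Conditions: HCl (0.5 M) in MeOH/THF, rt
Reagents that add atoms: none
Why: Acid‑catalysed acetal cleavage through the methoxymethyl oxocarbenium ion, trapped by methanol; dilute acid at room temperature is chosen because the 4'‑prenyl ether, on a ring deactivated by the para pyranone, should ionise far more slowly than the acetal.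

**Compound list**
1 | 4‑hydroxyphenylboronic acid pinacol ester | CC1(C)OB(c2ccc(O)cc2)OC1(C)C | starting material
2 | prenyl bromide (1‑bromo‑3‑methylbut‑2‑ene) | CC(C)=CCBr | starting material
3 | 4,4,5,5‑tetramethyl‑2‑[4‑(3‑methylbut‑2‑enyloxy)phenyl]‑1,3,2‑dioxaborolane | CC(C)=CCOc1ccc(cc1)B1OC(C)(C)C(C)(C)O1 | intermediate
4 | pyromeconic acid (3‑hydroxy‑4H‑pyran‑4‑one) | O=c1ccocc1O | starting material
5 | 3‑hydroxy‑2‑iodo‑4H‑pyran‑4‑one | O=c1ccoc(I)c1O | intermediate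
6 | 2‑iodo‑3‑(methoxymethoxy)‑4H‑pyran‑4‑one | COCOc1c(I)occc1=O | intermediate
7 | 3‑(methoxymethoxy)‑2‑[4‑(3‑methylbut‑2‑enyloxy)phenyl]‑4H‑pyran‑4‑one | COCOc1c(-c2ccc(OCC=C(C)C)cc2)occc1=O | intermediate
8 | squaric acid | O=C1C(O)=C(O)C1=O | starting material
9 | 3,4‑dichlorocyclobut‑3‑ene‑1,2‑dione | O=C1C(Cl)=C(Cl)C1=O | intermediate
10 | 3,4‑bis[2‑(trimethylsilyl)ethoxy]cyclobut‑3‑ene‑1,2‑dione | C[Si](C)(C)CCOC1=C(OCC[Si](C)(C)C)C(=O)C1=O | intermediate
11 | 4‑hydroxy‑2,3‑bis[2‑(trimethylsilyl)ethoxy]cyclobut‑2‑en‑1‑one (racemic, not isolated) | C[Si](C)(C)CCOC1=C(OCC[Si](C)(C)C)C(O)C1=O | intermediate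
12 | 3‑[2‑(trimethylsilyl)ethoxy]cyclobut‑3‑ene‑1,2‑dione | C[Si](C)(C)CCOC1=CC(=O)C1=O | intermediate
13 | chloro{5‑(methoxymethoxy)‑6‑[4‑(3‑methylbut‑2‑enyloxy)phenyl]‑4‑oxo‑4H‑pyran‑2‑yl}magnesium (LiCl complex, not isolated) | COCOc1c(-c2ccc(OCC=C(C)C)cc2)oc([Mg]Cl)cc1=O | intermediate
14 | 4‑hydroxy‑4‑{5‑(methoxymethoxy)‑6‑[4‑(3‑methylbut‑2‑enyloxy)phenyl]‑4‑oxo‑4H‑pyran‑2‑yl}‑3‑[2‑(trimethylsilyl)ethoxy]cyclobut‑2‑en‑1‑one (racemic) | O=C1C=C(OCC[Si](C)(C)C)C1(O)c1cc(=O)c(OCOC)c(-c2ccc(OCC=C(C)C)cc2)o1 | intermediate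
15 | 4‑methoxy‑4‑{5‑(methoxymethoxy)‑6‑[4‑(3‑methylbut‑2‑enyloxy)phenyl]‑4‑oxo‑4H‑pyran‑2‑yl}‑3‑[2‑(trimethylsilyl)ethoxy]cyclobut‑2‑en‑1‑one (racemic) | O=C1C=C(OCC[Si](C)(C)C)C1(OC)c1cc(=O)c(OCOC)c(-c2ccc(OCC=C(C)C)cc2)o1 | intermediate
16 | (3Z)‑4‑methoxy‑4‑{5‑(methoxymethoxy)‑6‑[4‑(3‑methylbut‑2‑enyloxy)phenyl]‑4‑oxo‑4H‑pyran‑2‑yl}‑3‑[2‑(trimethylsilyl)ethoxy]buta‑1,3‑dien‑1‑one (vinylketene, not isolated) | O=C=C/C(OCC[Si](C)(C)C)=C(/OC)c1cc(=O)c(OCOC)c(-c2ccc(OCC=C(C)C)cc2)o1 | intermediate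
17 | 8‑methoxy‑3‑(methoxymethoxy)‑2‑[4‑(3‑methylbut‑2‑enyloxy)phenyl]‑7‑[2‑(trimethylsilyl)ethoxy]‑4aH‑chromene‑4,5‑dione (racemic dienone, not isolated) | COC1=C2OC(-c3ccc(OCC=C(C)C)cc3)=C(OCOC)C(=O)C2C(=O)C=C1OCC[Si](C)(C)C | intermediate
18 | 5‑hydroxy‑8‑methoxy‑3‑(methoxymethoxy)‑2‑[4‑(3‑methylbut‑2‑enyloxy)phenyl]‑7‑[2‑(trimethylsilyl)ethoxy]‑4H‑chromen‑4‑one | COc1c(OCC[Si](C)(C)C)cc(O)c2c(=O)c(OCOC)c(-c3ccc(OCC=C(C)C)cc3)oc12 | intermediate
19 | 5,7‑dihydroxy‑8‑methoxy‑3‑(methoxymethoxy)‑2‑[4‑(3‑methylbut‑2‑enyloxy)phenyl]‑4H‑chromen‑4‑one | COc1c(O)cc(O)c2c(=O)c(OCOC)c(-c3ccc(OCC=C(C)C)cc3)oc12 | intermediate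
20 | 3,5,7‑trihydroxy‑8‑methoxy‑4'‑prenyloxyflavone | COc1c(O)cc(O)c2c(=O)c(O)c(-c3ccc(OCC=C(C)C)cc3)oc12 | target

**Step count**
Total: 12 steps. Longest linear sequence: 8 steps (4 → 5 → 6 → 7 → 14 → 15 → 18 → 19 → 20; the squaric acid branch 8 → 9 → 10 → 12 → 14 → … → 20 is also 8).

**Steps most likely to fail**

1. Step 8. Deprotonation may leak to C5–H next to the carbonyl, the magnesiated pyranone may add to unreacted 7 during the metalation, and the amine‑containing mixture may erode the sensitive dione 12. The fallback sets out from 7 and comes back at 14. Zincation of 7 with TMPZnCl·LiCl (THF, 0 °C → rt) should give a stable organozinc, which is quenched with iodine to 2‑iodo‑5‑(methoxymethoxy)‑6‑[4‑(3‑methylbut‑2‑enyloxy)phenyl]‑4H‑pyran‑4‑one F1. At this stable halide the site of metalation can be proven and any isomer removed. Iodine–magnesium exchange (iPrMgCl·LiCl, THF, −78 °C, minutes) then generates the Grignard reagent 13 free of amine, and addition to 12 at −78 °C should deliver 14.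

2. Step 10. Closure of the ketene onto the cross‑conjugated, electron‑poor C5=C6 bond may be slow, so that the temperature then required brings on aromatic Claisen rearrangement of the prenyl ether or ketene oligomerisation. The fallback sets out from 6 and comes back at 18; it carries ring B as a benzyl ether so that forcing thermolysis is harmless.
   - Suzuki coupling of 6 with 4‑(benzyloxy)phenylboronic acid (conditions of step 4) gives 2‑[4‑(benzyloxy)phenyl]‑3‑(methoxymethoxy)‑4H‑pyran‑4‑one F2.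
   - Magnesiation and addition to 12 as in step 8 give 4‑{6‑[4‑(benzyloxy)phenyl]‑5‑(methoxymethoxy)‑4‑oxo‑4H‑pyran‑2‑yl}‑4‑hydroxy‑3‑[2‑(trimethylsilyl)ethoxy]cyclobut‑2‑en‑1‑one F3.
   - Ag2O/MeI gives 4‑{6‑[4‑(benzyloxy)phenyl]‑5‑(methoxymethoxy)‑4‑oxo‑4H‑pyran‑2‑yl}‑4‑methoxy‑3‑[2‑(trimethylsilyl)ethoxy]cyclobut‑2‑en‑1‑one F4.
   - Ring expansion in mesitylene at 160 °C should give 2‑[4‑(benzyloxy)phenyl]‑5‑hydroxy‑8‑methoxy‑3‑(methoxymethoxy)‑7‑[2‑(trimethylsilyl)ethoxy]‑4H‑chromen‑4‑one F5.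
   - Hydrogenolysis (H2, Pd/C, EtOAc, rt) frees 5‑hydroxy‑2‑(4‑hydroxyphenyl)‑8‑methoxy‑3‑(methoxymethoxy)‑7‑[2‑(trimethylsilyl)ethoxy]‑4H‑chromen‑4‑one F6.
   - Alkylation of F6 with 2 (K2CO3, acetone, rt) should return 18, since the chelated 5‑OH is inert under these conditions.

3. Step 9. Alkylation of the hindered tertiary alcohol may be sluggish, or the strained ketol may open under the silver oxide. The fallback sets out from 14 and comes back at 18. The free carbinol 14 is thermolysed directly (degassed PhMe, 110 °C, Ar; the parent hydroxy variant of the same ring expansion). This should give 5,8‑dihydroxy‑3‑(methoxymethoxy)‑2‑[4‑(3‑methylbut‑2‑enyloxy)phenyl]‑7‑[2‑(trimethylsilyl)ethoxy]‑4H‑chromen‑4‑one F7, kept under argon to avoid air oxidation. MeI (1.1 equiv) and K2CO3 in degassed acetone should then methylate only the free 8‑OH, because the 5‑OH is locked in a hydrogen bond to the C4 carbonyl; this gives 18.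

**Further compounds**
F1 | step 8 | 2‑iodo‑5‑(methoxymethoxy)‑6‑[4‑(3‑methylbut‑2‑enyloxy)phenyl]‑4H‑pyran‑4‑one | COCOc1c(-c2ccc(OCC=C(C)C)cc2)oc(I)cc1=O
F2 | step 10 | 2‑[4‑(benzyloxy)phenyl]‑3‑(methoxymethoxy)‑4H‑pyran‑4‑one | COCOc1c(-c2ccc(OCc3ccccc3)cc2)occc1=O
F3 | step 10 | 4‑{6‑[4‑(benzyloxy)phenyl]‑5‑(methoxymethoxy)‑4‑oxo‑4H‑pyran‑2‑yl}‑4‑hydroxy‑3‑[2‑(trimethylsilyl)ethoxy]cyclobut‑2‑en‑1‑one (racemic) | O=C1C=C(OCC[Si](C)(C)C)C1(O)c1cc(=O)c(OCOC)c(-c2ccc(OCc3ccccc3)cc2)o1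
F4 | step 10 | 4‑{6‑[4‑(benzyloxy)phenyl]‑5‑(methoxymethoxy)‑4‑oxo‑4H‑pyran‑2‑yl}‑4‑methoxy‑3‑[2‑(trimethylsilyl)ethoxy]cyclobut‑2‑en‑1‑one (racemic) | O=C1C=C(OCC[Si](C)(C)C)C1(OC)c1cc(=O)c(OCOC)c(-c2ccc(OCc3ccccc3)cc2)o1
F5 | step 10 | 2‑[4‑(benzyloxy)phenyl]‑5‑hydroxy‑8‑methoxy‑3‑(methoxymethoxy)‑7‑[2‑(trimethylsilyl)ethoxy]‑4H‑chromen‑4‑one | COc1c(OCC[Si](C)(C)C)cc(O)c2c(=O)c(OCOC)c(-c3ccc(OCc4ccccc4)cc3)oc12
F6 | step 10 | 5‑hydroxy‑2‑(4‑hydroxyphenyl)‑8‑methoxy‑3‑(methoxymethoxy)‑7‑[2‑(trimethylsilyl)ethoxy]‑4H‑chromen‑4‑one | COc1c(OCC[Si](C)(C)C)cc(O)c2c(=O)c(OCOC)c(-c3ccc(O)cc3)oc12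
F7 | step 9 | 5,8‑dihydroxy‑3‑(methoxymethoxy)‑2‑[4‑(3‑methylbut‑2‑enyloxy)phenyl]‑7‑[2‑(trimethylsilyl)ethoxy]‑4H‑chromen‑4‑one | Oc1c(OCC[Si](C)(C)C)cc(O)c2c(=O)c(OCOC)c(-c3ccc(OCC=C(C)C)cc3)oc12
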